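**Retrosynthetic overview**
- The target is (13Z)-19-acetoxylabda-8(17),13-dien-15-oic acid in the normal labdane series (4S,5R,9S,10R). Rings A and B, all four stereocentres, the C8 methylene and the C19 oxygen are bought intact in trans-communic acid, so no ring is formed.
- Key disconnection C12–C13: a light-driven nickel/iridium coupling of a C12 radical (from the C12 alcohol) with (Z)-3-iodobut-2-enoic acid, which brings C13–C16 with the Z geometry already fixed.
- The C12 alcohol comes from site-selective ozonolysis and borohydride reduction of the side-chain diene; the C19 acetate comes from hydride reduction of the C19 acid and acetylation.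
- The iodo acid comes from but-2-ynoic acid by anti addition of hydrogen iodide.

Assumption: trans-communic acid (the main diterpene acid of juniper berries and sandarac resin, listed by natural-product suppliers) is taken as the purchasable chiral starting material.

Abbreviations: dtbbpy = 4,4'-di-tert-butyl-2,2'-bipyridine; ppy = 2-phenylpyridinate; DMA = N,N-dimethylacetamide; MTBE = methyl tert-butyl ether.

**Step 1**
Reactants: 1 trans-communic acid, (4S,5R,9S,10R,12E)-labda-8(17),12,14-trien-19-oic acid
Product: 2 trans-communol, (4S,5R,9S,10R,12E)-labda-8(17),12,14-trien-19-ol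
Conditions: LiAlH4 (3 equiv), THF, 0 °C to reflux, 6 h; Fieser work-up
Reagents that add atoms: none
Why: Hydride reduction of a carboxylic acid (LiAlH4 reduction) takes the axial C19 acid to the neopentyl alcohol, while the unactivated diene and the exocyclic alkene are inert to hydride and no stereocentre is touched.

**Step 2**
Reactants: 2 trans-communol
Product: 3 (4S,5R,9S,10R,12E)-labda-8(17),12,14-trien-19-yl acetate
Conditions: Ac2O, pyridine, DMAP (5 mol %), CH2Cl2, rt
Reagents that add atoms: acetic anhydride, CC(=O)OC(C)=O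
Why: DMAP-catalysed acylation (nucleophilic catalysis) of the only hydroxyl group installs the C19 acetate of the target, which then also protects this oxygen for the rest of the route.

**Step 3**
Reactants: 3 (4S,5R,9S,10R,12E)-labda-8(17),12,14-trien-19-yl acetate
Product: 5 (4S,5R,9S,10R)-19-acetoxy-13,14,15,16-tetranorlabd-8(17)-en-12-ol, via C12 aldehyde 4 (not isolated)
Conditions: O3 (about 1 equiv, stopped when Sudan Red 7B fades), pyridine (3 equiv), CH2Cl2, −78 °C; then NaBH4, MeOH, −78 to 0 °C
Reagents that add atoms: ozone, [O-][O+]=O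
Why: Site-selective ozonolysis (Criegee mechanism) with reductive work-up: electrophilic ozone consumes the electron-rich trisubstituted C12=C13 bond of the diene faster than the 1,1-disubstituted C8=C17 bond, which is screened by the C20 methyl and the C9 side chain; pyridine turns the carbonyl oxide directly into the aldehyde, and cold NaBH4 reduces it at once without touching the hindered acetate or C9, which is not alpha to the carbonyl.

**Step 4**
Reactants: 6 but-2-ynoic acid
Product: 7 (Z)-3-iodobut-2-enoic acid
Conditions: NaI (1.6 equiv), AcOH, 110 °C, 3 h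
Reagents that add atoms: sodium iodide, [Na+].[I-]
Why: Hydroiodination of an ynoic acid by conjugate addition of iodide and anti protonation puts iodine cis to the carboxyl group, giving the Z acid, which is purified by crystallisation.

**Step 5**
Reactants: 5 (4S,5R,9S,10R)-19-acetoxy-13,14,15,16-tetranorlabd-8(17)-en-12-ol, 7 (Z)-3-iodobut-2-enoic acid, 8 5,7-di-tert-butyl-3-phenyl-1,3-benzoxazol-3-ium tetrafluoroborate
Product: 10 (4S,5R,9S,10R,13Z)-19-acetoxylabda-8(17),13-dien-15-oic acid (target), via alkoxybenzoxazoline adduct 9 (not isolated)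
Conditions: 8 (1.2 equiv), pyridine (1.2 equiv), MTBE, rt, 20 min; then 7 (1.5 equiv), quinuclidine (3 equiv), NiBr2(dtbbpy) (10 mol %), Ir(ppy)2(dtbbpy)PF6 (1 mol %), DMA/MTBE, 450 nm LEDs, rt, 16 h; aq. citric acid work-up
Reagents that add atoms: none
Why: Proposed new method: a stereoretentive metallaphotoredox deoxygenative alkenylation that uses the unprotected (Z)-β-iodo acid as the electrophile; the excited iridium photocatalyst oxidises the aminal nitrogen of adduct 9, quinuclidine removes the aminal C–H proton, and β-scission expels the benzoxazolone and frees the primary C12 radical, while zerovalent nickel inserts into the carbon–iodine bond of the carboxylate of 7 and the cis carboxylate closes a five-membered oxanickelacyclopentenone (the Hoberg-type nickelalactone otherwise reached from an alkyne, CO2 and zerovalent nickel) that cannot rotate, so radical capture at divalent nickel and reductive elimination from trivalent nickel forge C12–C13 with C12 held cis to the carboxyl group (13Z), and the reduced iridium complex returns monovalent nickel to zerovalent nickel; the low triplet energy of Ir(ppy)2(dtbbpy)PF6 rules out sensitised Z/E scrambling, and no stereocentre is formed or touched; closest known reaction type: nickel/photoredox deoxygenative arylation of benzoxazolium-activated alcohols with aryl halides, together with the stereospecific alkylation of nickelalactones.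

**Compound list**
1 | trans-communic acid, (4S,5R,9S,10R,12E)-labda-8(17),12,14-trien-19-oic acid | C=C1CC[C@H]2[C@@](C)(C(=O)O)CCC[C@]2(C)[C@H]1C/C=C(\C)C=C | starting material
2 | trans-communol, (4S,5R,9S,10R,12E)-labda-8(17),12,14-trien-19-ol | C=C1CC[C@H]2[C@@](C)(CO)CCC[C@]2(C)[C@H]1C/C=C(\C)C=C | intermediate
3 | (4S,5R,9S,10R,12E)-labda-8(17),12,14-trien-19-yl acetate | C=C1CC[C@H]2[C@@](C)(COC(C)=O)CCC[C@]2(C)[C@H]1C/C=C(\C)C=C | intermediate
4 | (4S,5R,9S,10R)-19-acetoxy-13,14,15,16-tetranorlabd-8(17)-en-12-al | C=C1CC[C@H]2[C@@](C)(COC(C)=O)CCC[C@]2(C)[C@H]1CC=O | intermediate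
5 | (4S,5R,9S,10R)-19-acetoxy-13,14,15,16-tetranorlabd-8(17)-en-12-ol | C=C1CC[C@H]2[C@@](C)(COC(C)=O)CCC[C@]2(C)[C@H]1CCO | intermediate
6 | but-2-ynoic acid | CC#CC(=O)O | starting material
7 | (Z)-3-iodobut-2-enoic acid | C/C(I)=C/C(=O)O | intermediate
8 | 5,7-di-tert-butyl-3-phenyl-1,3-benzoxazol-3-ium tetrafluoroborate | CC(C)(C)c1cc(C(C)(C)C)c2oc[n+](-c3ccccc3)c2c1.F[B-](F)(F)F | starting material
9 | 2-{[(4S,5R,9S,10R)-19-acetoxy-13,14,15,16-tetranorlabd-8(17)-en-12-yl]oxy}-5,7-di-tert-butyl-3-phenyl-2,3-dihydro-1,3-benzoxazole (both epimers at the aminal carbon) | C=C1CC[C@H]2[C@@](C)(COC(C)=O)CCC[C@]2(C)[C@H]1CCOC1Oc2c(C(C)(C)C)cc(C(C)(C)C)cc2N1c1ccccc1 | intermediate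
10 | (4S,5R,9S,10R,13Z)-19-acetoxylabda-8(17),13-dien-15-oic acid | C=C1CC[C@H]2[C@@](C)(COC(C)=O)CCC[C@]2(C)[C@H]1CC/C(C)=C\C(=O)O | target

**Step count**
Total step count: 5. Longest linear sequence: 4 (steps 1, 2, 3 and 5; step 4 is a one-step side branch).

**Three steps most likely to fail**

Step 5 (the proposed new coupling). It may fail if the free carboxylate degrades adduct 9, if the nickelalactone is too stable to capture the radical, or if protodeiodination of 7 outruns coupling. The fallback uses known two-electron chemistry, sets out from 5 and comes back at 10. An Appel reaction (CBr4, PPh3, CH2Cl2, 0 °C) gives (4S,5R,9S,10R)-19-acetoxy-12-bromo-13,14,15,16-tetranorlabd-8(17)-ene F3. Zinc insertion (activated Zn dust, LiCl, THF, 50 °C) gives [(4S,5R,9S,10R)-19-acetoxy-13,14,15,16-tetranorlabd-8(17)-en-12-yl]zinc bromide F4. Negishi coupling with purchased ethyl (Z)-3-iodobut-2-enoate (C/C(I)=C/C(=O)OCC; Pd(PPh3)4, THF, rt) proceeds with retention to ethyl (4S,5R,9S,10R,13Z)-19-acetoxylabda-8(17),13-dien-15-oate F5. LiOH (THF/MeOH/H2O) cleaves both esters to (4S,5R,9S,10R,13Z)-19-hydroxylabda-8(17),13-dien-15-oic acid F6. Ac2O/pyridine, then aqueous NaHCO3 to hydrolyse the mixed anhydride and acidification, re-acetylates C19 and returns 10.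

Step 3 (site-selective ozonolysis). Ozone may attack the terminal vinyl group first or over-oxidise the C8=C17 bond. The fallback sets out from 3 and comes back at 4. Epoxidation of the most nucleophilic, trisubstituted C12=C13 bond (mCPBA, 1.0 equiv, NaHCO3, CH2Cl2, −20 °C) gives (4S,5R,9S,10R)-19-acetoxy-12,13-epoxylabda-8(17),14-diene F2 as a mixture of epoxide diastereomers. Periodic acid (H5IO6, THF/H2O, 0 °C) cleaves the epoxide to aldehyde 4, which is reduced with NaBH4 as in step 3 to give 5.

Step 1 (reduction of the hindered axial acid). The insoluble aluminium carboxylate of the neopentyl-type C19 acid may reduce sluggishly. The fallback sets out from 1 and comes back at 2. O-alkylation of the carboxylate (MeI, K2CO3, DMF, rt), which avoids attack at the hindered carbonyl, gives methyl (4S,5R,9S,10R,12E)-labda-8(17),12,14-trien-19-oate F1. Its reduction with LiAlH4 (Et2O, 0 °C to rt) gives 2.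

**Further compounds**
F1 | step 1 | methyl (4S,5R,9S,10R,12E)-labda-8(17),12,14-trien-19-oate | C=C1CC[C@H]2[C@@](C)(C(=O)OC)CCC[C@]2(C)[C@H]1C/C=C(\C)C=C
F2 | step 3 | (4S,5R,9S,10R)-19-acetoxy-12,13-epoxylabda-8(17),14-diene (epoxide diastereomers) | C=C1CC[C@H]2[C@@](C)(COC(C)=O)CCC[C@]2(C)[C@H]1CC1OC1(C)C=C
F3 | step 5 | (4S,5R,9S,10R)-19-acetoxy-12-bromo-13,14,15,16-tetranorlabd-8(17)-ene | C=C1CC[C@H]2[C@@](C)(COC(C)=O)CCC[C@]2(C)[C@H]1CCBr
F4 | step 5 | [(4S,5R,9S,10R)-19-acetoxy-13,14,15,16-tetranorlabd-8(17)-en-12-yl]zinc bromide | C=C1CC[C@H]2[C@@](C)(COC(C)=O)CCC[C@]2(C)[C@H]1CC[Zn]Br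
F5 | step 5 | ethyl (4S,5R,9S,10R,13Z)-19-acetoxylabda-8(17),13-dien-15-oate | C=C1CC[C@H]2[C@@](C)(COC(C)=O)CCC[C@]2(C)[C@H]1CC/C(C)=C\C(=O)OCC
F6 | step 5 | (4S,5R,9S,10R,13Z)-19-hydroxylabda-8(17),13-dien-15-oic acid | C=C1CC[C@H]2[C@@](C)(CO)CCC[C@]2(C)[C@H]1CC/C(C)=C\C(=O)O
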